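Readings and results were computed for substances that don't exist; the scatter is artificial.

At 10.0 min Thursday's flask, the very flask asked about, reads 44 % right-handed substrate and 7 % left-handed substrate, an excess of 72.5 % among what is left of the two.

| setting | Thursday's | flask |
|---|---|---|
| left-handed substrate | 0.40 M | 0.40 M |
| right-handed substrate | 0.40 M | 0.40 M |
| coupling partner | 0.60 M | 0.600 M |
| free catalyst | 2 mM | 2.0 mM |
| added ligand | 1.2 mM | 1.2 mM |
| impurity | 0.76 mM | 0.76 mM |
| remark | the very flask that is asked about, followed so far |  |
| time |  | 25 min |

- Thursday's (time / min: right-handed substrate / %, left-handed substrate / %): 2.50: 49, 32; 5.00: 48, 16; 8.00: 47, 8; 10.0: 44, 7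

(each reading ± 1.5 percentage points)

- free catalyst is single-handed; left-handed substrate and right-handed substrate are mirror images of each other, charged as a racemate, each of them at the stated concentration

- whether the excess of right-handed substrate over left-handed substrate among what is left of the two reaches 80 % by 25 min (no / yes)
- the highest excess of right-handed substrate over left-handed substrate among what is left of the two up to 25 min

How far must the left-handed substrate fall? Let f and r be the fractions of the right-handed and left-handed substrate left of their own charges; an excess of 80 % then needs r/f = 0.111.

How does r follow f? The four readings of Thursday's flask, pooled, give 21.5 for the selectivity factor s, defined as ln r over ln f, the E of a kinetic resolution. Frozen at that reading, r = f^s, so the level falls at f = 0.898. That is 50.1 % of both substrates reacted, less than the 75.0 % that the coupling partner covers.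

Is there time? On the pooled readings, f decays at 0.00983 min⁻¹. By balance on the last readings of Thursday's flask, the coupling partner reads 34.7 % of its charge at 10.0 min. Assuming that the loss of right-handed substrate follows the coupling partner and that the coupling partner holds this level, the pace afterwards is reckoned at half the mean so far. This reckoning gives f = 0.840 at 25 min, lower than the level needs, and a top of 94.5 %.

The forecast, holding that “the catalyst seems alive”, says yes with a top of 96 %, slightly above this reckoning.

The flask gives yes and a top of 94.8 %.

    coupling partner + catalyst intermediate A → free catalyst + left-handed product (k = 2.60 M⁻¹ s⁻¹)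
    coupling partner + catalyst intermediate B → free catalyst + right-handed product (k = 1.00 M⁻¹ s⁻¹)
    free catalyst + left-handed substrate ⇌ catalyst intermediate A (K = 13.0 M⁻¹, k = 420 M⁻¹ s⁻¹)
    free catalyst ⇌ dormant form (K = 9.60, k = 0.00120 s⁻¹)
    free catalyst + right-handed substrate ⇌ catalyst intermediate B (K = 1.70 M⁻¹, k = 10.0 M⁻¹ s⁻¹)
    free catalyst + added ligand ⇌ idle complex, settled at all times (K = 380 M⁻¹)
    free catalyst + impurity → spent catalyst (k = 2500 M⁻¹ s⁻¹)

The excess reaches 80 % at 12.5 min, with 50.4 % of both substrates reacted and 44.6 % of the two charged together left as right-handed substrate. Put to use once more, s as read from Thursday's readings turns the 83 % of its charge that the right-handed substrate keeps unbound at 25 min into r = 1.75 %, while the left-handed substrate stands at 2.2 % of its charge.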